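**Retrosynthetic overview**
- The strategy rests on the trans-2,3-disubstituted dihydrofuran ring O1–C2–C3–C3a–C7a of the furo[3,2-c]pyran-4-one. Aryl on C2 and an acyl-level carbon on C3 (C6' of the hydroxypyranone) mark this ring as the ring-contracted isomer of a 2-aryl-2,3-dihydropyrano[4,3-b]pyran-4,5-dione, a flavanone analogue.
- Late disconnections: the three silyl ethers; the 4-hydroxy-2-pyranone ring back to a C3 carboxylic acid (dioxinone acylation, acylketene cyclisation); the styryl C=C back to the 6-methyl group (aldol condensation of the carboxylate dianion, whose carboxylate shields C3–H).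
- Key disconnection: C3–C3a, formed by oxidative 1,2-shift of the pyranone carbon from the ketone carbon to the α-carbon with PhI(OAc)2 in HC(OMe)3/MeOH; added acid is needed so that the enol ether can form.
- The flavanone analogue comes from dehydroacetic acid via the chromone analogue 4 and an enantioselective conjugate arylation. C2 is thus set by an irreversible C–C bond formation, because a reversible oxa-Michael closure of the acidic, strongly chelated 3-cinnamoyl-4-hydroxypyranone could not be relied on to hold an ee.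
- Ring order: 2-pyranone (present in dehydroacetic acid), 4-pyranone (step 1), its contraction to the dihydrofuran (step 5), hydroxypyranone (step 10).

Key step: step 5

Assumption: the sense of induction of t-BuPyOx on 4 is taken to follow the cyclohexenone and chromone series (S-ligand gives the R product, hence the R-ligand here); the ligand antipode is exchanged if the assignment of 10 shows otherwise.

**Step 1**
Reactants: 1 dehydroacetic acid (3-acetyl-4-hydroxy-6-methyl-2H-pyran-2-one); 2 N,N-dimethylformamide dimethyl acetal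
Product: 4 7-methyl-4H,5H-pyrano[4,3-b]pyran-4,5-dione, via enaminone 3 (not isolated)
Conditions: 2 (1.1 equiv), toluene, 90 °C; evaporate; AcOH, 100 °C
Reagents that add atoms: none
Why: Enaminone formation at the acidic acetyl CH3, then acid-promoted addition–elimination of the 4-OH at the enaminone β-carbon with loss of dimethylamine, is the standard chromone synthesis from o-hydroxyaryl methyl ketones and closes the 4-pyranone ring.

**Step 2**
Reactants: 5 4-bromobenzene-1,2-diol
Product: 6 4-bromo-1,2-bis(triisopropylsilyloxy)benzene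
Conditions: TIPSCl (2.5 equiv), imidazole (5 equiv), DMF, 40 °C
Reagents that add atoms: triisopropylsilyl chloride, CC(C)[Si](Cl)(C(C)C)C(C)C
Why: Imidazole-promoted phenol silylation; aryl TIPS ethers should withstand the acid of step 5 and the amide bases of steps 8 and 9, donate less than alkyl ethers, and fall to fluoride at the end.

**Step 3**
Reactants: 6 4-bromo-1,2-bis(triisopropylsilyloxy)benzene
Product: 9 [3,4-bis(triisopropylsilyloxy)phenyl]boronic acid, via aryllithium 7 (not isolated), via lithium triisopropyl arylborate 8 (not isolated)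
Conditions: n-BuLi, THF, −78 °C; B(OiPr)3, −78 °C to rt; 1 M HCl, 0 °C
Reagents that add atoms: n-butyllithium, [Li]CCCC (lithium of 7 and 8 only); triisopropyl borate, CC(C)OB(OC(C)C)OC(C)C; water, O
Why: Bromine–lithium exchange and borylation, clean here because the lithiated carbon is meta and para to the silyloxy groups, so no oxygen-to-carbon silyl shift is possible.

**Step 4**
Reactants: 4 7-methyl-4H,5H-pyrano[4,3-b]pyran-4,5-dione; 9 [3,4-bis(triisopropylsilyloxy)phenyl]boronic acid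
Product: 10 (2S)-2-[3,4-bis(triisopropylsilyloxy)phenyl]-7-methyl-2,3-dihydro-4H,5H-pyrano[4,3-b]pyran-4,5-dione
Conditions: Pd(OCOCF3)2 (5 mol %), (R)-t-BuPyOx (6 mol %), NH4PF6 (30 mol %), H2O (5 equiv), ClCH2CH2Cl, 40–60 °C; neutral work-up
Reagents that add atoms: none
Why: Enantioselective conjugate addition of an arylboronic acid under divalent palladium catalysis, known for chromones; the aryl–palladium species adds across C2=C3 on the face left open by the tert-butyl group of the ligand (sets C2 as S), and the palladium enolate is protonated in a base-free medium that disfavours β-elimination of the ring oxygen.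

**Step 5**
Reactants: 10 (2S)-2-[3,4-bis(triisopropylsilyloxy)phenyl]-7-methyl-2,3-dihydro-4H,5H-pyrano[4,3-b]pyran-4,5-dione
Product: 12 methyl (2S,3S)-2-[3,4-bis(triisopropylsilyloxy)phenyl]-6-methyl-4-oxo-2,3-dihydro-4H-furo[3,2-c]pyran-3-carboxylate (trans), via methyl enol ether 11 (not isolated)
Conditions: PhI(OAc)2 (1.2 equiv), conc. H2SO4 (0.5 equiv), HC(OMe)3/MeOH 4:1, 0 °C to rt, short time; aq NaHCO3
Reagents that add atoms: trimethyl orthoformate, COC(OC)OC (methoxy group of the ester)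
Why: Proposed new method: HC(OMe)3 and acid turn the C4 ketone of 10 into the methyl enol ether 11, PhI(OAc)2 places trivalent iodine on C3 from the face opposite the C2 aryl group, methanol caps C4 as the dimethyl ketal, and the ring bond C4–C4a, antiperiplanar to the equatorial C3–iodine bond, shifts from C4 to C3 as iodobenzene leaves, so that the old C4 ends up outside the ring as a dimethoxycarbenium ion that gives the methyl ester on work-up. The closest known reaction type is the PhI(OAc)2/H2SO4/HC(OMe)3 ring contraction of flavanones to trans methyl 2-aryl-2,3-dihydrobenzofuran-3-carboxylates, and the new element is that the migrating carbon is C3 of a 4-alkoxy-2-pyranone (the nucleophilic end of the push-pull alkene C8a=C4a) instead of an arene carbon. The dihydrofuran O1–C2–C3–C3a–C7a is closed by this 1,2-shift, that is by a 3-exo-tet attack of C4a on C3 through a cyclopropane-bridged cation held as an oxocarbenium ion by O1, followed by rupture of C4–C4a under the push of the two methoxy groups. C3 is the only new stereocentre: inversion at a carbon whose iodine stood trans to the aryl group places the ester trans to it (2S,3S), the same epimer is favoured at equilibrium, and C2 takes no part. The step needs migration of C4a in preference to the C2 aryl shift and to elimination giving the 4-pyranone, and it must outrun acid-induced retro-oxa-Michael opening; the bulky aryl group stays equatorial and cannot align with the C3–iodine bond, the crowded silyloxy groups donate less than alkoxy groups, and low temperature with short contact time limits ring opening.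

**Step 6**
Reactants: 12 methyl (2S,3S)-2-[3,4-bis(triisopropylsilyloxy)phenyl]-6-methyl-4-oxo-2,3-dihydro-4H-furo[3,2-c]pyran-3-carboxylate
Product: 13 (2S,3S)-2-[3,4-bis(triisopropylsilyloxy)phenyl]-6-methyl-4-oxo-2,3-dihydro-4H-furo[3,2-c]pyran-3-carboxylic acid
Conditions: Me3SnOH (6 equiv), ClCH2CH2Cl, 75 °C; 1 M HCl wash
Reagents that add atoms: trimethyltin hydroxide, C[Sn](C)(C)O (oxygen of the carboxyl OH)
Why: Me3SnOH-mediated methyl ester cleavage is close to neutral and is the usual choice for 2-aryl-2,3-dihydrofuran-3-carboxylates, which hydroxide would open by β-elimination of the ring oxygen; the conjugated lactone and the aryl silyl ethers are much less reactive.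

**Step 7**
Reactants: 14 4-hydroxybenzaldehyde
Product: 15 4-(triisopropylsilyloxy)benzaldehyde
Conditions: TIPSCl (1.2 equiv), imidazole (2.5 equiv), DMF, rt
Reagents that add atoms: triisopropylsilyl chloride, CC(C)[Si](Cl)(C(C)C)C(C)C
Why: Imidazole-promoted phenol silylation, giving an aldehyde without an acidic proton for the carbanion chemistry of step 8.

**Step 8**
Reactants: 13 (2S,3S)-2-[3,4-bis(triisopropylsilyloxy)phenyl]-6-methyl-4-oxo-2,3-dihydro-4H-furo[3,2-c]pyran-3-carboxylic acid; 15 4-(triisopropylsilyloxy)benzaldehyde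
Product: 18 (2S,3S)-2-[3,4-bis(triisopropylsilyloxy)phenyl]-4-oxo-6-[(E)-2-(4-triisopropylsilyloxyphenyl)ethenyl]-2,3-dihydro-4H-furo[3,2-c]pyran-3-carboxylic acid, via dilithio dianion 16 (not isolated), via aldol carbinol 17 (not isolated)
Conditions: LDA (2.2 equiv), THF, −78 °C; 15 (1.2 equiv), −78 °C; AcOH quench, extraction; crude 17, TsOH·H2O (10 mol %), toluene, 60 °C
Reagents that add atoms: lithium diisopropylamide, [Li]N(C(C)C)C(C)C (lithium of 16 only)
Why: Vinylogous aldol condensation of a 6-methyl-4-alkoxy-2-pyranone; the carboxylate formed first makes C3–H non-acidic, so the second equivalent of LDA deprotonates the 6-CH3 (anion delocalised through C6=C7–C7a=C3a–C4=O), and E1 dehydration of the p-silyloxybenzylic carbinol gives the conjugated E alkene under thermodynamic control and erases the carbinol centre.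

**Step 9**
Reactants: 18 (2S,3S)-2-[3,4-bis(triisopropylsilyloxy)phenyl]-4-oxo-6-[(E)-2-(4-triisopropylsilyloxyphenyl)ethenyl]-2,3-dihydro-4H-furo[3,2-c]pyran-3-carboxylic acid; 19 2,2,6-trimethyl-4H-1,3-dioxin-4-one
Product: 22 (2S,3S)-2-[3,4-bis(triisopropylsilyloxy)phenyl]-3-[2-(2,2-dimethyl-4-oxo-4H-1,3-dioxin-6-yl)acetyl]-6-[(E)-2-(4-triisopropylsilyloxyphenyl)ethenyl]-2,3-dihydro-4H-furo[3,2-c]pyran-4-one, via acyl imidazole 20 (not isolated), via lithium dienolate 21 (not isolated)
Conditions: 18, CDI (1.1 equiv), THF, rt; separately 19 (4 equiv), LiHMDS (4 equiv), THF, −78 °C, then Et2Zn (4 equiv), −78 to −20 °C; add 20, −20 °C; cold 1 M HCl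
Reagents that add atoms: 1,1'-carbonyldiimidazole, O=C(n1ccnc1)n1ccnc1 (imidazolyl group of 20 only); lithium hexamethyldisilazide, [Li]N([Si](C)(C)C)[Si](C)(C)C (lithium of 21 only)
Why: Crossed Claisen γ-C-acylation of the dioxinone dienolate by an acyl imidazole; Et2Zn lowers the basicity of the dienolate as in acylations with epimerisable acyl donors, and 22 is deprotonated at once at the CH2 between ketone and dioxinone, which keeps the ketone from enolising towards C3.

**Step 10**
Reactants: 22 (2S,3S)-2-[3,4-bis(triisopropylsilyloxy)phenyl]-3-[2-(2,2-dimethyl-4-oxo-4H-1,3-dioxin-6-yl)acetyl]-6-[(E)-2-(4-triisopropylsilyloxyphenyl)ethenyl]-2,3-dihydro-4H-furo[3,2-c]pyran-4-one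
Product: 24 (2S,3S)-2-[3,4-bis(triisopropylsilyloxy)phenyl]-3-(4-hydroxy-2-oxo-2H-pyran-6-yl)-6-[(E)-2-(4-triisopropylsilyloxyphenyl)ethenyl]-2,3-dihydro-4H-furo[3,2-c]pyran-4-one, via acylketene 23 (not isolated)
Conditions: toluene (0.01 M), 110 °C
Reagents that add atoms: none
Why: Retro-hetero-Diels–Alder loss of acetone gives the acylketene, which the enol oxygen of the δ-ketone captures to close the 4-hydroxy-2-pyranone under neutral conditions, so C2 and C3 are not exposed to base and any enolisation at C3 returns to the favoured trans isomer.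

**Step 11**
Reactants: 24 (2S,3S)-2-[3,4-bis(triisopropylsilyloxy)phenyl]-3-(4-hydroxy-2-oxo-2H-pyran-6-yl)-6-[(E)-2-(4-triisopropylsilyloxyphenyl)ethenyl]-2,3-dihydro-4H-furo[3,2-c]pyran-4-one
Product: 25 (2S,3S)-2-(3,4-dihydroxyphenyl)-3-(4-hydroxy-2-oxo-2H-pyran-6-yl)-6-[(E)-2-(4-hydroxyphenyl)ethenyl]-2,3-dihydro-4H-furo[3,2-c]pyran-4-one (CNP0330607.1)
Conditions: Et3N·3HF (excess), THF/MeCN, rt, under argon
Reagents that add atoms: none
Why: Fluoride-driven cleavage of the three aryl silyl ethers in a slightly acidic amine–HF medium, which avoids both phenoxide-induced air oxidation of the catechol and base-induced β-elimination across C3–C2–O1.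

**Compound list**
1 | dehydroacetic acid (3-acetyl-4-hydroxy-6-methyl-2H-pyran-2-one) | CC(=O)c1c(O)cc(C)oc1=O | starting material
2 | N,N-dimethylformamide dimethyl acetal | COC(OC)N(C)C | starting material
3 | 3-[(2E)-3-(dimethylamino)prop-2-enoyl]-4-hydroxy-6-methyl-2H-pyran-2-one | CN(C)/C=C/C(=O)c1c(O)cc(C)oc1=O | intermediate
4 | 7-methyl-4H,5H-pyrano[4,3-b]pyran-4,5-dione | O=C1C=COc2cc(C)oc(=O)c12 | intermediate
5 | 4-bromobenzene-1,2-diol | Oc1ccc(Br)cc1O | starting material
6 | 4-bromo-1,2-bis(triisopropylsilyloxy)benzene | Brc1ccc(O[Si](C(C)C)(C(C)C)C(C)C)c(O[Si](C(C)C)(C(C)C)C(C)C)c1 | intermediate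
7 | [3,4-bis(triisopropylsilyloxy)phenyl]lithium | [Li]c1ccc(O[Si](C(C)C)(C(C)C)C(C)C)c(O[Si](C(C)C)(C(C)C)C(C)C)c1 | intermediate
8 | lithium [3,4-bis(triisopropylsilyloxy)phenyl]triisopropoxyborate | [Li+].CC(C)O[B-](OC(C)C)(OC(C)C)c1ccc(O[Si](C(C)C)(C(C)C)C(C)C)c(O[Si](C(C)C)(C(C)C)C(C)C)c1 | intermediate
9 | [3,4-bis(triisopropylsilyloxy)phenyl]boronic acid | OB(O)c1ccc(O[Si](C(C)C)(C(C)C)C(C)C)c(O[Si](C(C)C)(C(C)C)C(C)C)c1 | intermediate
10 | (2S)-2-[3,4-bis(triisopropylsilyloxy)phenyl]-7-methyl-2,3-dihydro-4H,5H-pyrano[4,3-b]pyran-4,5-dione (same skeleton as pyrano[3,2-c]pyran-4,5-dione) | O=C1C[C@@H](c2ccc(O[Si](C(C)C)(C(C)C)C(C)C)c(O[Si](C(C)C)(C(C)C)C(C)C)c2)Oc2cc(C)oc(=O)c12 | intermediate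
11 | (2S)-2-[3,4-bis(triisopropylsilyloxy)phenyl]-4-methoxy-7-methyl-2H,5H-pyrano[4,3-b]pyran-5-one | COC1=C[C@@H](c2ccc(O[Si](C(C)C)(C(C)C)C(C)C)c(O[Si](C(C)C)(C(C)C)C(C)C)c2)Oc2cc(C)oc(=O)c12 | intermediate
12 | methyl (2S,3S)-2-[3,4-bis(triisopropylsilyloxy)phenyl]-6-methyl-4-oxo-2,3-dihydro-4H-furo[3,2-c]pyran-3-carboxylate (trans) | COC(=O)[C@H]1c2c(cc(C)oc2=O)O[C@@H]1c1ccc(O[Si](C(C)C)(C(C)C)C(C)C)c(O[Si](C(C)C)(C(C)C)C(C)C)c1 | intermediate
13 | (2S,3S)-2-[3,4-bis(triisopropylsilyloxy)phenyl]-6-methyl-4-oxo-2,3-dihydro-4H-furo[3,2-c]pyran-3-carboxylic acid | OC(=O)[C@H]1c2c(cc(C)oc2=O)O[C@@H]1c1ccc(O[Si](C(C)C)(C(C)C)C(C)C)c(O[Si](C(C)C)(C(C)C)C(C)C)c1 | intermediate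
14 | 4-hydroxybenzaldehyde | O=Cc1ccc(O)cc1 | starting material
15 | 4-(triisopropylsilyloxy)benzaldehyde | O=Cc1ccc(O[Si](C(C)C)(C(C)C)C(C)C)cc1 | intermediate
16 | dilithium salt of 13 (carboxylate and 6-CH2 carbanion) | [Li+].[Li+].[O-]C(=O)[C@H]1c2c(cc([CH2-])oc2=O)O[C@@H]1c1ccc(O[Si](C(C)C)(C(C)C)C(C)C)c(O[Si](C(C)C)(C(C)C)C(C)C)c1 | intermediate
17 | (2S,3S)-2-[3,4-bis(triisopropylsilyloxy)phenyl]-6-[2-hydroxy-2-(4-triisopropylsilyloxyphenyl)ethyl]-4-oxo-2,3-dihydro-4H-furo[3,2-c]pyran-3-carboxylic acid (both carbinol epimers) | OC(=O)[C@H]1c2c(cc(CC(O)c3ccc(O[Si](C(C)C)(C(C)C)C(C)C)cc3)oc2=O)O[C@@H]1c1ccc(O[Si](C(C)C)(C(C)C)C(C)C)c(O[Si](C(C)C)(C(C)C)C(C)C)c1 | intermediate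
18 | (2S,3S)-2-[3,4-bis(triisopropylsilyloxy)phenyl]-4-oxo-6-[(E)-2-(4-triisopropylsilyloxyphenyl)ethenyl]-2,3-dihydro-4H-furo[3,2-c]pyran-3-carboxylic acid | OC(=O)[C@H]1c2c(cc(/C=C/c3ccc(O[Si](C(C)C)(C(C)C)C(C)C)cc3)oc2=O)O[C@@H]1c1ccc(O[Si](C(C)C)(C(C)C)C(C)C)c(O[Si](C(C)C)(C(C)C)C(C)C)c1 | intermediate
19 | 2,2,6-trimethyl-4H-1,3-dioxin-4-one | CC1=CC(=O)OC(C)(C)O1 | starting material
20 | N-acylimidazole of acid 18 (2S,3S) | O=C(n1ccnc1)[C@H]1c2c(cc(/C=C/c3ccc(O[Si](C(C)C)(C(C)C)C(C)C)cc3)oc2=O)O[C@@H]1c1ccc(O[Si](C(C)C)(C(C)C)C(C)C)c(O[Si](C(C)C)(C(C)C)C(C)C)c1 | intermediate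
21 | lithium 2,2-dimethyl-6-methylidene-1,3-dioxin-4-olate | [Li+].C=C1C=C([O-])OC(C)(C)O1 | intermediate
22 | (2S,3S)-2-[3,4-bis(triisopropylsilyloxy)phenyl]-3-[2-(2,2-dimethyl-4-oxo-4H-1,3-dioxin-6-yl)acetyl]-6-[(E)-2-(4-triisopropylsilyloxyphenyl)ethenyl]-2,3-dihydro-4H-furo[3,2-c]pyran-4-one | CC1(C)OC(=O)C=C(CC(=O)[C@H]2c3c(cc(/C=C/c4ccc(O[Si](C(C)C)(C(C)C)C(C)C)cc4)oc3=O)O[C@@H]2c2ccc(O[Si](C(C)C)(C(C)C)C(C)C)c(O[Si](C(C)C)(C(C)C)C(C)C)c2)O1 | intermediate
23 | acylketene from 22 (3,5-dioxopent-1-en-1-one carrying the (2S,3S)-furopyranone at C5) | O=C=CC(=O)CC(=O)[C@H]1c2c(cc(/C=C/c3ccc(O[Si](C(C)C)(C(C)C)C(C)C)cc3)oc2=O)O[C@@H]1c1ccc(O[Si](C(C)C)(C(C)C)C(C)C)c(O[Si](C(C)C)(C(C)C)C(C)C)c1 | intermediate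
24 | (2S,3S)-2-[3,4-bis(triisopropylsilyloxy)phenyl]-3-(4-hydroxy-2-oxo-2H-pyran-6-yl)-6-[(E)-2-(4-triisopropylsilyloxyphenyl)ethenyl]-2,3-dihydro-4H-furo[3,2-c]pyran-4-one | O=c1cc(O)cc([C@H]2c3c(cc(/C=C/c4ccc(O[Si](C(C)C)(C(C)C)C(C)C)cc4)oc3=O)O[C@@H]2c2ccc(O[Si](C(C)C)(C(C)C)C(C)C)c(O[Si](C(C)C)(C(C)C)C(C)C)c2)o1 | intermediate
25 | (2S,3S)-2-(3,4-dihydroxyphenyl)-3-(4-hydroxy-2-oxo-2H-pyran-6-yl)-6-[(E)-2-(4-hydroxyphenyl)ethenyl]-2,3-dihydro-4H-furo[3,2-c]pyran-4-one (CNP0330607.1) | O=c1cc(O)cc([C@H]2c3c(cc(/C=C/c4ccc(O)cc4)oc3=O)O[C@@H]2c2ccc(O)c(O)c2)o1 | target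

**Totals**
Total step count: 11.
Longest linear sequence: 9 steps (2, 3, 4, 5, 6, 8, 9, 10, 11, from 4-bromobenzene-1,2-diol).

**Steps most likely to fail**

**Step 5.**
- What may go wrong: the C2 aryl group may migrate in place of C4a. The iodane may be lost by elimination, giving the 4-pyranone. Acid may open the dihydropyranone ring by retro-oxa-Michael reaction, which erodes C2 and exposes the enone to oxidative rearrangement. A silyl group may be lost, after which the freed catechol would be oxidised.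
- Fallback (known chemistry): it sets out from bromide 6. A Heck reaction with methyl acrylate (Pd(OAc)2, P(o-tol)3, Et3N, DMF, 100 °C) should give methyl (E)-3-[3,4-bis(triisopropylsilyloxy)phenyl]acrylate F1. Oxidative radical [3+2] annulation of commercial 4-hydroxy-6-methyl-2H-pyran-2-one onto F1 follows, with Mn(OAc)3·2H2O in AcOH at 60 °C. In it the pyranone C3 radical adds to the ester-bearing alkene carbon, and the benzylic radical is oxidised by trivalent manganese to the cation and captured by the 4-oxygen. This should give the racemic trans methyl 2-aryl-6-methyl-4-oxo-2,3-dihydrofuro[3,2-c]pyran-3-carboxylate F2. Preparative chromatography on a chiral stationary phase then delivers the (2S,3S) enantiomer, and the route is rejoined at 12.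

**Step 4.**
- What may go wrong: the pyranone oxygen may be lost from the palladium enolate by β-elimination, opening the ring. Water may attack C2 of 4. The electron-rich boronic acid may protodeboronate. Facial selectivity may be modest on an acceptor that can chelate through its two neighbouring carbonyl groups.
- Fallback: it sets out from bromide 6 and dione 4. Bromine–lithium exchange to 7 and transmetalation with ZnCl2 give [3,4-bis(triisopropylsilyloxy)phenyl]zinc chloride F3. Rhodium-catalysed asymmetric 1,4-addition of F3 to 4 is then run in the presence of Me3SiCl ([RhCl((S)-binap)]2 or its antipode as the sense of induction requires, THF, 20 °C). This procedure is known for 4-quinolones and traps the enolate as it forms, as (2S)-2-[3,4-bis(triisopropylsilyloxy)phenyl]-7-methyl-4-(trimethylsilyloxy)-2H,5H-pyrano[4,3-b]pyran-5-one F4. Brief hydrolysis with citric acid in THF/H2O at 0 °C returns to the route at 10.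

**Step 9.**
- What may go wrong: the dienolate may deprotonate the acyl imidazole at C3–H. Ketene formation or β-elimination of O1 would follow, opening the ring with loss of both stereocentres. O-acylation of the dienolate may compete.
- Fallback: a base-free acylation that sets out from acid 18. 1-Chloro-N,N,2-trimethylprop-1-en-1-amine in CH2Cl2 at 0 °C gives the (2S,3S) acid chloride F5 under neutral conditions. Uncatalysed γ-acylation of 1-methoxy-1,3-bis(trimethylsilyloxy)buta-1,3-diene by F5 (CH2Cl2, −78 to 20 °C, aqueous work-up) gives methyl 3,5-dioxo-5-[(2S,3S)-furopyranon-3-yl]pentanoate F6. Lactonisation of F6 with DBU in toluene deprotonates only the strongly acidic tricarbonyl chain and rejoins the route at 24, bypassing 22 and 23.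

**Further compounds**
F1 | step 5 | methyl (E)-3-[3,4-bis(triisopropylsilyloxy)phenyl]acrylate | COC(=O)/C=C/c1ccc(O[Si](C(C)C)(C(C)C)C(C)C)c(O[Si](C(C)C)(C(C)C)C(C)C)c1
F2 | step 5 | racemic trans methyl 2-[3,4-bis(triisopropylsilyloxy)phenyl]-6-methyl-4-oxo-2,3-dihydro-4H-furo[3,2-c]pyran-3-carboxylate (1:1 mixture of 12 and its enantiomer) | COC(=O)[C@H]1c2c(cc(C)oc2=O)O[C@@H]1c1ccc(O[Si](C(C)C)(C(C)C)C(C)C)c(O[Si](C(C)C)(C(C)C)C(C)C)c1.COC(=O)[C@@H]1c2c(cc(C)oc2=O)O[C@H]1c1ccc(O[Si](C(C)C)(C(C)C)C(C)C)c(O[Si](C(C)C)(C(C)C)C(C)C)c1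
F3 | step 4 | [3,4-bis(triisopropylsilyloxy)phenyl]zinc chloride | Cl[Zn]c1ccc(O[Si](C(C)C)(C(C)C)C(C)C)c(O[Si](C(C)C)(C(C)C)C(C)C)c1
F4 | step 4 | (2S)-2-[3,4-bis(triisopropylsilyloxy)phenyl]-7-methyl-4-(trimethylsilyloxy)-2H,5H-pyrano[4,3-b]pyran-5-one | C[Si](C)(C)OC1=C[C@@H](c2ccc(O[Si](C(C)C)(C(C)C)C(C)C)c(O[Si](C(C)C)(C(C)C)C(C)C)c2)Oc2cc(C)oc(=O)c12
F5 | step 9 | (2S,3S)-2-[3,4-bis(triisopropylsilyloxy)phenyl]-4-oxo-6-[(E)-2-(4-triisopropylsilyloxyphenyl)ethenyl]-2,3-dihydro-4H-furo[3,2-c]pyran-3-carbonyl chloride | ClC(=O)[C@H]1c2c(cc(/C=C/c3ccc(O[Si](C(C)C)(C(C)C)C(C)C)cc3)oc2=O)O[C@@H]1c1ccc(O[Si](C(C)C)(C(C)C)C(C)C)c(O[Si](C(C)C)(C(C)C)C(C)C)c1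
F6 | step 9 | methyl 5-{(2S,3S)-2-[3,4-bis(triisopropylsilyloxy)phenyl]-4-oxo-6-[(E)-2-(4-triisopropylsilyloxyphenyl)ethenyl]-2,3-dihydro-4H-furo[3,2-c]pyran-3-yl}-3,5-dioxopentanoate | COC(=O)CC(=O)CC(=O)[C@H]1c2c(cc(/C=C/c3ccc(O[Si](C(C)C)(C(C)C)C(C)C)cc3)oc2=O)O[C@@H]1c1ccc(O[Si](C(C)C)(C(C)C)C(C)C)c(O[Si](C(C)C)(C(C)C)C(C)C)c1
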